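**Plan**

1. Cuts: the bond from the quaternary ring carbon C1' to the side-chain CH2 and, with it, the C1'–CH3 bond, with the exocyclic C2'=CH2 carried as a ketone; in the chromene, O1–C2 (Pd-allyl etherification) and C4–C4a (alkyne hydroarylation).
2. Forward: the arene is oxygenated (steps 1–3), the tertiary aryl ether is made (step 4) and the pyran ring is closed by gold (step 7) to give a 2-vinylchromene; the cyclohexane ring comes intact from 2-methylcyclohexenone (steps 8–10); the halves are joined in step 11, then methylenation and desilylation.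
3. Key event: a three-component union at C1'. The side-chain CH2 migrates from boron onto the α-carbon of an α-bromo ketone enolate, and the boron enolate left behind is methylated in the same flask.
4. Enabling feature: C1' lies next to C2', whose exocyclic methylene is a latent C=O, so C1' is an α-carbon that can take two carbon groups in turn; the C3' methyl across that carbonyl steers the second one.
5. Stereochemistry: chromene C2 from the chiral Pd ligand (step 4); C3' from an ene-reductase (step 8); C1' from methylation anti to the C3' methyl (step 11).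

Key step: step 11

Assumption: the (R,R)-Trost ligand is taken to deliver the (S)-ether in step 4, by analogy with its additions to butadiene monoxide; if the sense proves opposite, the (S,S)-ligand is used.

**Route**

Step 1
Reactants: 1 2-methoxybenzene-1,4-diol
Product: 2 1,4-bis(triisopropylsilyloxy)-2-methoxybenzene
Conditions: TIPSCl (2.3 equiv), imidazole, DMF, rt
Reagents that add atoms: triisopropylsilyl chloride, CC(C)[Si](Cl)(C(C)C)C(C)C
Why: Imidazole-promoted O-silylation of both phenols; the bulky TIPS ethers should survive the later organolithium and borane steps and come off with fluoride at the end.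

Step 2
Reactants: 2 1,4-bis(triisopropylsilyloxy)-2-methoxybenzene
Product: 3 1-bromo-4-methoxy-2,5-bis(triisopropylsilyloxy)benzene
Conditions: NBS (1.0 equiv), MeCN, 0 °C → rt
Reagents that add atoms: N-bromosuccinimide, O=C1CCC(=O)N1Br
Why: Electrophilic aromatic bromination; the position para to the methoxy group is the most activated open site, while the site between OMe and OTIPS is shielded.

Step 3
Reactants: 3 1-bromo-4-methoxy-2,5-bis(triisopropylsilyloxy)benzene
Product: 5 4-methoxy-2,5-bis(triisopropylsilyloxy)phenol, via arylboronate 4 (not isolated)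
Conditions: B(OiPr)3, then n-BuLi, THF–toluene, −78 °C; AcOH, 30% H2O2, 0 °C → rt
Reagents that add atoms: hydrogen peroxide, OO
Why: Bromine–lithium exchange with in situ borate trapping (which should outrun O→C silyl migration), then oxidation of the aryl boronate to the phenol at the same carbon.

Step 4
Reactants: 5 4-methoxy-2,5-bis(triisopropylsilyloxy)phenol; 6 2-methyl-2-vinyloxirane (racemic)
Product: 7 (2S)-2-[4-methoxy-2,5-bis(triisopropylsilyloxy)phenoxy]-2-methylbut-3-en-1-ol
Conditions: Pd2(dba)3·CHCl3 (1 mol %), (R,R)-DACH-phenyl Trost ligand (3 mol %), CH2Cl2, rt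
Reagents that add atoms: none
Why: Tsuji–Trost-type asymmetric allylic etherification run as a dynamic kinetic asymmetric transformation of the vinyl epoxide; the π-allyl faces interconvert, and the chiral ligand together with the hydrogen bond from the phenol to the Pd-bound alkoxide should direct attack to the tertiary carbon and set the (S) ether centre.

Step 5
Reactants: 7 (2S)-2-[4-methoxy-2,5-bis(triisopropylsilyloxy)phenoxy]-2-methylbut-3-en-1-ol
Product: 8 (2S)-2-[4-methoxy-2,5-bis(triisopropylsilyloxy)phenoxy]-2-methylbut-3-enal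
Conditions: Dess–Martin periodinane, NaHCO3, CH2Cl2, 0 °C → rt
Reagents that add atoms: none
Why: Dess–Martin oxidation of a neopentyl-type primary alcohol; the aldehyde has no α-hydrogen, so the stereocentre cannot epimerise.

Step 6
Reactants: 8 (2S)-2-[4-methoxy-2,5-bis(triisopropylsilyloxy)phenoxy]-2-methylbut-3-enal
Product: 9 (3S)-3-[4-methoxy-2,5-bis(triisopropylsilyloxy)phenoxy]-3-methylpent-1-en-4-yne
Conditions: TMSCHN2, n-BuLi, THF, −78 °C; then 8, −78 → 0 °C
Reagents that add atoms: trimethylsilyldiazomethane, C[Si](C)(C)C=[N+]=[N-]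
Why: One-carbon homologation of the aldehyde to the terminal alkyne by the Colvin rearrangement; the conditions are free of alkoxide, so the aryl silyl ethers should stay on and the quaternary stereocentre is not touched.

Step 7
Reactants: 9 (3S)-3-[4-methoxy-2,5-bis(triisopropylsilyloxy)phenoxy]-3-methylpent-1-en-4-yne
Product: 10 (2S)-2-ethenyl-6-methoxy-2-methyl-5,8-bis(triisopropylsilyloxy)-2H-chromene
Conditions: [JohnPhosAu(MeCN)]SbF6 (2 mol %), CH2Cl2, rt
Reagents that add atoms: none
Why: Gold(I)-catalysed 6-endo-dig intramolecular hydroarylation of an aryl propargyl ether closes the pyran ring at the only free ortho carbon; no o-quinone methide is involved, so the C2 configuration should be kept.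

Step 8
Reactants: 11 2-methylcyclohex-2-en-1-one
Product: 12 (2R)-2-methylcyclohexan-1-one
Conditions: ene-reductase of the Old Yellow Enzyme family (e.g. OYE1), NADP+ (cat.), glucose, glucose dehydrogenase, phosphate buffer pH 7, 30 °C
Reagents that add atoms: none
Why: Biocatalytic asymmetric reduction of the activated C=C bond; enzymes of this family are known to give the (R)-ketone from this substrate, by hydride delivery to C3 and protonation at C2 in the active site.

Step 9
Reactants: 12 (2R)-2-methylcyclohexan-1-one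
Product: 13 trimethyl{[(6R)-6-methylcyclohex-1-en-1-yl]oxy}silane
Conditions: LDA, THF, −78 °C; TMSCl, −78 °C → rt
Reagents that add atoms: chlorotrimethylsilane, C[Si](C)(C)Cl
Why: Kinetic deprotonation at the CH2 side and O-silylation; the methine stereocentre is not deprotonated, so its configuration is kept.

Step 10
Reactants: 13 trimethyl{[(6R)-6-methylcyclohex-1-en-1-yl]oxy}silane
Product: 14 (6R)-2-bromo-6-methylcyclohexan-1-one (mixture of C2 epimers)
Conditions: NBS, NaHCO3, THF, −78 → 0 °C
Reagents that add atoms: N-bromosuccinimide, O=C1CCC(=O)N1Br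
Why: Regiospecific electrophilic α-bromination of the silyl enol ether under buffered conditions; the C2 epimers converge to one enolate in the next step.

Step 11
Reactants: 10 (2S)-2-ethenyl-6-methoxy-2-methyl-5,8-bis(triisopropylsilyloxy)-2H-chromene; 14 (6R)-2-bromo-6-methylcyclohexan-1-one
Product: 17 (2R,6R)-2-{2-[(2S)-6-methoxy-2-methyl-5,8-bis(triisopropylsilyloxy)-2H-chromen-2-yl]ethyl}-2,6-dimethylcyclohexan-1-one, via alkylborane 15 (not isolated), via boron enolate 16 (not isolated)
Conditions: 9-BBN (1.05 equiv), THF, 0 °C → rt; add 14, then LiHMDS (1.0 equiv), −78 → 0 °C; MeLi (1.0 equiv), −78 °C; MeI, DMPU, −78 → 0 °C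
Reagents that add atoms: iodomethane, CI
Why: Proposed new method: 9-BBN adds only to the terminal vinyl group of 10 to give 15; LiHMDS removes the acidic CHBr proton of 14, the bromo enolate binds boron through C2, and the side-chain CH2 migrates from boron to C2 as bromide leaves, which forms the C2–CH2 bond and leaves the regiodefined boron enolate 16; MeLi then activates 16 at boron so that MeI methylates C2. The closest known reaction types are the organoborane alkylation of α-bromo ketone enolates with B-alkyl-9-BBN reagents (1,2-metalate shift) and the C-alkylation of enolates released from enol borinates, as after a Hooz reaction; their union in one flask to make a quaternary carbon beside an α'-stereocentre is the untested part. No ring is closed. The new quaternary centre C2 is controlled by the C6 methyl group, which should sit pseudoaxial to avoid allylic strain with the O–boron group, so that MeI enters on the opposite face and places the two methyl groups trans (2R,6R). The step needs transfer of the primary alkyl and not of the cyclooctyl ring (secured by the 9-BBN unit), enolate formation at C2 and not at C6 (secured first by the bromine, then by the boron shift), and an untouched C6–H (no proton shuttle is present until the quench).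

Step 12
Reactants: 17 (2R,6R)-2-{2-[(2S)-6-methoxy-2-methyl-5,8-bis(triisopropylsilyloxy)-2H-chromen-2-yl]ethyl}-2,6-dimethylcyclohexan-1-one
Product: 18 (2S)-2-{2-[(1R,3R)-1,3-dimethyl-2-methylidenecyclohexyl]ethyl}-6-methoxy-2-methyl-5,8-bis(triisopropylsilyloxy)-2H-chromene
Conditions: Tebbe reagent (2 equiv), pyridine (cat.), THF–toluene, −40 °C → rt
Reagents that add atoms: Tebbe reagent, C[Al-]1(C)C[Ti](C2C=CC=C2)(C2C=CC=C2)[Cl+]1
Why: Tebbe olefination; the non-basic titanium methylidene should methylenate the hindered ketone by [2+2] addition and cycloreversion without enolising it, so the C6 centre is kept.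

Step 13
Reactants: 18 (2S)-2-{2-[(1R,3R)-1,3-dimethyl-2-methylidenecyclohexyl]ethyl}-6-methoxy-2-methyl-5,8-bis(triisopropylsilyloxy)-2H-chromene
Product: 19 (2S)-2-{2-[(1R,3R)-1,3-dimethyl-2-methylidenecyclohexyl]ethyl}-6-methoxy-2-methyl-2H-chromene-5,8-diol
Conditions: TBAF (2.4 equiv), AcOH (2.4 equiv), THF, 0 °C, argon; work-up with degassed aq. NH4Cl/Na2S2O4
Reagents that add atoms: none
Why: Fluoride cleavage of both aryl silyl ethers under acetic acid buffering; acid-free and air-free conditions should spare the chromene stereocentre, the exocyclic alkene and the oxidation-prone hydroquinone.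

**Compound list**

1 | 2-methoxybenzene-1,4-diol (2-methoxyhydroquinone) | COc1cc(O)ccc1O | starting material
2 | 1,4-bis(triisopropylsilyloxy)-2-methoxybenzene | COc1cc(O[Si](C(C)C)(C(C)C)C(C)C)ccc1O[Si](C(C)C)(C(C)C)C(C)C | intermediate
3 | 1-bromo-4-methoxy-2,5-bis(triisopropylsilyloxy)benzene | COc1cc(O[Si](C(C)C)(C(C)C)C(C)C)c(Br)cc1O[Si](C(C)C)(C(C)C)C(C)C | intermediate
4 | diisopropyl [4-methoxy-2,5-bis(triisopropylsilyloxy)phenyl]boronate | COc1cc(O[Si](C(C)C)(C(C)C)C(C)C)c(B(OC(C)C)OC(C)C)cc1O[Si](C(C)C)(C(C)C)C(C)C | intermediate (not isolated)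
5 | 4-methoxy-2,5-bis(triisopropylsilyloxy)phenol | COc1cc(O[Si](C(C)C)(C(C)C)C(C)C)c(O)cc1O[Si](C(C)C)(C(C)C)C(C)C | intermediate
6 | 2-methyl-2-vinyloxirane (isoprene monoxide, racemic) | CC1(C=C)CO1 | starting material
7 | (2S)-2-[4-methoxy-2,5-bis(triisopropylsilyloxy)phenoxy]-2-methylbut-3-en-1-ol | C=C[C@@](Oc1cc(O[Si](C(C)C)(C(C)C)C(C)C)c(OC)cc1O[Si](C(C)C)(C(C)C)C(C)C)(C)CO | intermediate
8 | (2S)-2-[4-methoxy-2,5-bis(triisopropylsilyloxy)phenoxy]-2-methylbut-3-enal | C=C[C@@](Oc1cc(O[Si](C(C)C)(C(C)C)C(C)C)c(OC)cc1O[Si](C(C)C)(C(C)C)C(C)C)(C)C=O | intermediate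
9 | (3S)-3-[4-methoxy-2,5-bis(triisopropylsilyloxy)phenoxy]-3-methylpent-1-en-4-yne | C=C[C@@](Oc1cc(O[Si](C(C)C)(C(C)C)C(C)C)c(OC)cc1O[Si](C(C)C)(C(C)C)C(C)C)(C)C#C | intermediate
10 | (2S)-2-ethenyl-6-methoxy-2-methyl-5,8-bis(triisopropylsilyloxy)-2H-chromene | C=C[C@@]1(C)C=Cc2c(O[Si](C(C)C)(C(C)C)C(C)C)c(OC)cc(O[Si](C(C)C)(C(C)C)C(C)C)c2O1 | intermediate
11 | 2-methylcyclohex-2-en-1-one | CC1=CCCCC1=O | starting material
12 | (2R)-2-methylcyclohexan-1-one | O=C1[C@H](C)CCCC1 | intermediate
13 | trimethyl{[(6R)-6-methylcyclohex-1-en-1-yl]oxy}silane | C[C@@H]1CCCC=C1O[Si](C)(C)C | intermediate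
14 | (6R)-2-bromo-6-methylcyclohexan-1-one (mixture of C2 epimers) | O=C1[C@H](C)CCCC1Br | intermediate
15 | 9-{2-[(2S)-6-methoxy-2-methyl-5,8-bis(triisopropylsilyloxy)-2H-chromen-2-yl]ethyl}-9-borabicyclo[3.3.1]nonane | C(C[C@@]1(C)C=Cc2c(O[Si](C(C)C)(C(C)C)C(C)C)c(OC)cc(O[Si](C(C)C)(C(C)C)C(C)C)c2O1)B1C2CCCC1CCC2 | intermediate (not isolated)
16 | 9-({(6R)-2-{2-[(2S)-6-methoxy-2-methyl-5,8-bis(triisopropylsilyloxy)-2H-chromen-2-yl]ethyl}-6-methylcyclohex-1-en-1-yl}oxy)-9-borabicyclo[3.3.1]nonane | C[C@@H]1CCCC(CC[C@@]2(C)C=Cc3c(O[Si](C(C)C)(C(C)C)C(C)C)c(OC)cc(O[Si](C(C)C)(C(C)C)C(C)C)c3O2)=C1OB1C2CCCC1CCC2 | intermediate (not isolated)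
17 | (2R,6R)-2-{2-[(2S)-6-methoxy-2-methyl-5,8-bis(triisopropylsilyloxy)-2H-chromen-2-yl]ethyl}-2,6-dimethylcyclohexan-1-one | O=C1[C@H](C)CCC[C@]1(C)CC[C@@]1(C)C=Cc2c(O[Si](C(C)C)(C(C)C)C(C)C)c(OC)cc(O[Si](C(C)C)(C(C)C)C(C)C)c2O1 | intermediate
18 | (2S)-2-{2-[(1R,3R)-1,3-dimethyl-2-methylidenecyclohexyl]ethyl}-6-methoxy-2-methyl-5,8-bis(triisopropylsilyloxy)-2H-chromene | C=C1[C@H](C)CCC[C@]1(C)CC[C@@]1(C)C=Cc2c(O[Si](C(C)C)(C(C)C)C(C)C)c(OC)cc(O[Si](C(C)C)(C(C)C)C(C)C)c2O1 | intermediate
19 | (2S)-2-{2-[(1R,3R)-1,3-dimethyl-2-methylidenecyclohexyl]ethyl}-6-methoxy-2-methyl-2H-chromene-5,8-diol | C=C1[C@H](C)CCC[C@]1(C)CC[C@@]1(C)C=Cc2c(O)c(OC)cc(O)c2O1 | target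

**Summary**

Total step count: 13. Longest linear sequence: 10 steps (steps 1–7, then 11–13).

Steps most likely to fail, with fallbacks:

1. Step 11 (proposed new method). The bromo enolate may bind boron through oxygen or lose bromide before the 1,2-shift takes place, or the methylation may show poor facial selectivity. The fallback uses known chemistry, sets out from 13 and from borane 15, and returns at 17. Saegusa–Ito oxidation of 13 (Pd(OAc)2, MeCN, rt) should give (6R)-6-methylcyclohex-2-en-1-one F1. Iodine and pyridine in CH2Cl2 convert it into (6R)-2-iodo-6-methylcyclohex-2-en-1-one F2. B-alkyl Suzuki–Miyaura coupling of F2 with 15 (PdCl2(dppf), Ph3As, Cs2CO3, DMF–THF–H2O, rt) gives (6R)-2-{2-[(2S)-6-methoxy-2-methyl-5,8-bis(triisopropylsilyloxy)-2H-chromen-2-yl]ethyl}-6-methylcyclohex-2-en-1-one F3. Conjugate reduction of F3 with L-Selectride (THF, −78 °C) generates the same regiodefined enolate, which MeI should methylate anti to the C6 methyl group to give 17.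

2. Step 4. Attack of the hindered, electron-rich phenol on the π-allyl may be poorly regio- or enantioselective. The fallback sets out from 5 and returns at 9, and takes the stereocentre from an epoxidation instead. Sharpless asymmetric epoxidation of commercial (E)-3-methylpent-2-en-4-yn-1-ol (L-(+)-diethyl tartrate, Ti(OiPr)4, t-BuOOH, 4 Å sieves, CH2Cl2, −20 °C) should give [(2S,3S)-3-ethynyl-3-methyloxiran-2-yl]methanol F4. Ti(OiPr)4-mediated opening of F4 by phenol 5 at the tertiary propargylic carbon, with inversion, gives (2S,3R)-3-[4-methoxy-2,5-bis(triisopropylsilyloxy)phenoxy]-3-methylpent-4-yne-1,2-diol F5. Periodate cleavage (NaIO4, THF–pH 7 buffer) gives (2R)-2-[4-methoxy-2,5-bis(triisopropylsilyloxy)phenoxy]-2-methylbut-3-ynal F6. Wittig methylenation (Ph3P=CH2, THF, −78 → 0 °C) then gives 9.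

3. Step 12. Enolisation of the hindered ketone may compete with addition of the titanium methylidene, which would return ketone or epimerise C6. The fallback sets out from 17 and returns at 18 by a Peterson olefination. Addition of Me3SiCH2Li in the presence of CeCl3 (THF, −78 °C) should give (2R,6R)-2-{2-[(2S)-6-methoxy-2-methyl-5,8-bis(triisopropylsilyloxy)-2H-chromen-2-yl]ethyl}-2,6-dimethyl-1-[(trimethylsilyl)methyl]cyclohexan-1-ol F7 (either C1 epimer). Treatment of F7 with KH in THF eliminates silanolate to give 18.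

Further compounds
F1 | step 11 | (6R)-6-methylcyclohex-2-en-1-one | C[C@@H]1CCC=CC1=O
F2 | step 11 | (6R)-2-iodo-6-methylcyclohex-2-en-1-one | C[C@@H]1CCC=C(I)C1=O
F3 | step 11 | (6R)-2-{2-[(2S)-6-methoxy-2-methyl-5,8-bis(triisopropylsilyloxy)-2H-chromen-2-yl]ethyl}-6-methylcyclohex-2-en-1-one | C[C@@H]1CCC=C(CC[C@@]2(C)C=Cc3c(O[Si](C(C)C)(C(C)C)C(C)C)c(OC)cc(O[Si](C(C)C)(C(C)C)C(C)C)c3O2)C1=O
F4 | step 4 | [(2S,3S)-3-ethynyl-3-methyloxiran-2-yl]methanol | OC[C@@H]1O[C@@]1(C)C#C
F5 | step 4 | (2S,3R)-3-[4-methoxy-2,5-bis(triisopropylsilyloxy)phenoxy]-3-methylpent-4-yne-1,2-diol | OC[C@H](O)[C@@](Oc1cc(O[Si](C(C)C)(C(C)C)C(C)C)c(OC)cc1O[Si](C(C)C)(C(C)C)C(C)C)(C)C#C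
F6 | step 4 | (2R)-2-[4-methoxy-2,5-bis(triisopropylsilyloxy)phenoxy]-2-methylbut-3-ynal | O=C[C@@](Oc1cc(O[Si](C(C)C)(C(C)C)C(C)C)c(OC)cc1O[Si](C(C)C)(C(C)C)C(C)C)(C)C#C
F7 | step 12 | (2R,6R)-2-{2-[(2S)-6-methoxy-2-methyl-5,8-bis(triisopropylsilyloxy)-2H-chromen-2-yl]ethyl}-2,6-dimethyl-1-[(trimethylsilyl)methyl]cyclohexan-1-ol | C[Si](C)(C)CC1(O)[C@H](C)CCC[C@]1(C)CC[C@@]1(C)C=Cc2c(O[Si](C(C)C)(C(C)C)C(C)C)c(OC)cc(O[Si](C(C)C)(C(C)C)C(C)C)c2O1
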